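**Retrosynthetic overview**

1. The target is a (2R,3R)-2,3-cis flavan-3-yl aroate. The last step is global hydrogenolysis of five benzyl ethers, and before it a Baeyer–Villiger oxidation turns a C3–C(=O)Ar ketone into the C3–O–C(=O)Ar ester, so the aroyl ring is carried as a ketone.
2. The key disconnection is C2–C3 of ring C, made by an internal redox cyclisation: 1,5-hydride shift from the ArO–CH2–(ring B) ether to C4 of a benzylidene beta-keto ester, then closure of the C3 enolate onto the C2 oxocarbenium. One isomerisation builds ring C, the C4 methylene, C3 and the C2 stereocentre.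
3. The enabling feature: C2 carries H, the ring oxygen O1 and the electron-rich ring B, so before closure it is a hydridic benzyl aryl ether CH2 lying 1,5 to C4. C4 is a CH2 and C3 bears an oxygen that can be derived from an acyl group, so C4=C3 can be an electrophilic benzylidene 1,3-dicarbonyl.
4. The precursor comes from Knoevenagel condensation of 2,4-bis(benzyloxy)-6-{[3,4-bis(benzyloxy)benzyl]oxy}benzaldehyde (from 3,5-bis(benzyloxy)phenol by ortho-formylation and one O-alkylation) with an allyl aroylacetate (from 3-hydroxy-4,5-dimethoxybenzoic acid). The allyl ester is then removed by decarboxylation, and ketonisation of the resulting enol sets 2,3-cis.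
5. Ring order: rings A, B and the aroyl ring are bought; ring C is the only ring formed (step 7).

Key step: step 7

Remark: which antipode of the N,N'-dioxide ligand gives 2R cannot be derived from a rule for this substrate class; the sense of induction is to be established on the first run.

**Route**

Step 1
Reactants: 1 3-hydroxy-4,5-dimethoxybenzoic acid
Product: 2 benzyl 3-(benzyloxy)-4,5-dimethoxybenzoate
Conditions: BnBr (2.3 equiv), K2CO3, DMF, 60 °C
Reagents that add atoms: benzyl bromide, BrCc1ccccc1
Why: Williamson etherification of the phenol and SN2 alkylation of the carboxylate protect the one free phenol of the aroyl ring as a benzyl ether that survives all later steps and falls in the final hydrogenolysis.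

Step 2
Reactants: 2 benzyl 3-(benzyloxy)-4,5-dimethoxybenzoate
Product: 3 3-(benzyloxy)-4,5-dimethoxybenzoic acid
Conditions: LiOH, THF/MeOH/H2O, 50 °C; then aq. HCl
Reagents that add atoms: lithium hydroxide, [Li+].[OH-]
Why: Saponification cleaves the benzyl ester by acyl–oxygen attack while the aryl benzyl ether is inert to hydroxide.

Step 3
Reactants: 3 3-(benzyloxy)-4,5-dimethoxybenzoic acid
Product: 5 allyl 3-[3-(benzyloxy)-4,5-dimethoxyphenyl]-3-oxopropanoate, via acyl imidazolide 4 (not isolated)
Conditions: CDI, THF, rt; then added to LiCH2CO2CH2CH=CH2 (allyl acetate, LiN(i-Pr)2, 2.2 equiv each, THF, −78 °C), −78 → 0 °C; aq. NH4Cl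
Reagents that add atoms: allyl acetate, CC(=O)OCC=C
Why: Crossed Claisen condensation of the lithium enolate of allyl acetate with the acyl imidazolide gives the beta-keto ester, which is deprotonated as it forms and so cannot add a second enolate.

Step 4
Reactants: 6 3,5-bis(benzyloxy)phenol
Product: 8 2,4-bis(benzyloxy)-6-hydroxybenzaldehyde, via salicyl alcohol 7 (not isolated)
Conditions: MgCl2 (1.5 equiv), Et3N (3.8 equiv), (CH2O)n (7 equiv), MeCN, reflux; then aq. HCl
Reagents that add atoms: formaldehyde (as paraformaldehyde), C=O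
Why: Magnesium-mediated ortho-formylation of a phenol (Casnati–Skattebøl reaction), in which the magnesium phenoxide delivers formaldehyde to one of the two equivalent ortho positions and the resulting salicyl alcohol salt 7 is oxidised by a second formaldehyde through an Oppenauer-type hydride transfer, so that no formylation para to the free hydroxyl is expected.

Step 5
Reactants: 8 2,4-bis(benzyloxy)-6-hydroxybenzaldehyde; 9 3,4-bis(benzyloxy)benzyl chloride
Product: 10 2,4-bis(benzyloxy)-6-{[3,4-bis(benzyloxy)benzyl]oxy}benzaldehyde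
Conditions: K2CO3, Bu4NI (cat.), DMF, 60 °C
Reagents that add atoms: none
Why: Williamson etherification of the single free, hydrogen-bonded phenol with the benzylic chloride under iodide catalysis places the future C2 with ring B on the oxygen that becomes O1, and no regiochemical question arises because only one hydroxyl is free.

Step 6
Reactants: 10 2,4-bis(benzyloxy)-6-{[3,4-bis(benzyloxy)benzyl]oxy}benzaldehyde; 5 allyl 3-[3-(benzyloxy)-4,5-dimethoxyphenyl]-3-oxopropanoate
Product: 11 allyl 2-[3-(benzyloxy)-4,5-dimethoxybenzoyl]-3-(2,4-bis(benzyloxy)-6-{[3,4-bis(benzyloxy)benzyl]oxy}phenyl)prop-2-enoate (E/Z mixture)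
Conditions: piperidine (cat.), AcOH (cat.), toluene, reflux, Dean–Stark
Reagents that add atoms: none
Why: Knoevenagel condensation with azeotropic removal of water gives the benzylidene beta-keto ester, and both alkene isomers can be used because chelation in step 7 converges them on one enolate.

Step 7
Reactants: 11 allyl 2-[3-(benzyloxy)-4,5-dimethoxybenzoyl]-3-(2,4-bis(benzyloxy)-6-{[3,4-bis(benzyloxy)benzyl]oxy}phenyl)prop-2-enoate
Product: 13 allyl (2R)-5,7-bis(benzyloxy)-2-[3,4-bis(benzyloxy)phenyl]-3-[3-(benzyloxy)-4,5-dimethoxybenzoyl]chromane-3-carboxylate (C3 epimers), via oxocarbenium enolate zwitterion 12 (not isolated)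
Conditions: Sc(OTf)3 (10 mol%), C2-symmetric N,N'-dioxide bis-amide ligand from pipecolic acid and 2,6-diisopropylaniline with a propane-1,3-diyl linker (12 mol%; ligand antipode chosen to give 2R), 4 Å MS, ClCH2CH2Cl, 40–60 °C
Reagents that add atoms: none
Why: Proposed new method: two-point chelation of the 1,3-dicarbonyl by the chiral scandium triflate complex makes C4 hydride-accepting, and one hydrogen of the ortho ArO–CH2–(ring B) group, hydridic because the cation left behind is stabilised by O1 and by the para oxygen of ring B, is delivered to C4 through a six-membered transition state (1,5-hydride shift) to give the oxocarbenium–enolate zwitterion 12, whose C3 then bonds to C2; the closest known reaction type is the achiral Lewis-acid-catalysed 1,5-hydride shift/cyclisation of ortho-benzyloxy benzylidene malonates to 2-arylchromane-3,3-dicarboxylates, with asymmetric precedent only in the chiral-Lewis-acid versions of the analogous tert-amino cyclisations. Ring C closes by a 6-endo-trig (enolexo) attack of the enolate carbon on the oxocarbenium carbon. C2 is controlled by the ligand, which shields one face of the flat chelated enolate so that the (E)-oxocarbenium, with ring B pseudo-equatorial, can be engaged from one side only; the quaternary C3 is not controlled and is erased in step 8. The selectivity needed is the choice of hydride donor: of the two ortho OCH2 groups that can reach C4, the one carrying ring B should react far faster because its para oxygen stabilises the developing oxocarbenium, whereas the ortho benzyl ether lacks such a donor, and the para benzyl ether and the benzyl ethers of ring B and of the aroyl ring are out of reach. No reagent is consumed, since the step is an isomerisation.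

Step 8
Reactants: 13 allyl (2R)-5,7-bis(benzyloxy)-2-[3,4-bis(benzyloxy)phenyl]-3-[3-(benzyloxy)-4,5-dimethoxybenzoyl]chromane-3-carboxylate
Product: 16 [(2S,3R)-5,7-bis(benzyloxy)-2-[3,4-bis(benzyloxy)phenyl]chroman-3-yl][3-(benzyloxy)-4,5-dimethoxyphenyl]methanone (2,3-cis), via beta-keto acid 14 (not isolated), via exocyclic enol 15 (not isolated)
Conditions: Pd(PPh3)4 (5 mol%), HCO2H (3 equiv), Et3N (2 equiv), THF, 25 °C
Reagents that add atoms: none
Why: Palladium-catalysed deallylation by formate (Tsuji–Trost type) gives the beta-keto acid, which loses CO2 to the exocyclic enol 15, in which ring B at C2 sits pseudo-axial to avoid A(1,3) strain with the enol substituents, so the kinetic proton should reach C3 on the face anti to ring B and give the less stable 2,3-cis ketone, as in the classical ketonisation of 2-aryl-1-acylcyclohexane enols, while C2 is untouched (its descriptor changes from R to S only because the priorities at C2 change).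

Step 9
Reactants: 16 [(2S,3R)-5,7-bis(benzyloxy)-2-[3,4-bis(benzyloxy)phenyl]chroman-3-yl][3-(benzyloxy)-4,5-dimethoxyphenyl]methanone
Product: 17 (2R,3R)-5,7-bis(benzyloxy)-2-[3,4-bis(benzyloxy)phenyl]chroman-3-yl 3-(benzyloxy)-4,5-dimethoxybenzoate
Conditions: mCPBA, NaHCO3, CH2Cl2, 0 °C → rt, dark
Reagents that add atoms: meta-chloroperoxybenzoic acid, O=C(OO)c1cccc(Cl)c1
Why: Baeyer–Villiger oxidation, in which the secondary carbon C3 should migrate with retention in preference to the aryl group (two meta oxygens and a twisted para methoxy make it a poor migrator), converts the C-aroyl group into the O-aroyl ester with the 2,3-cis relationship intact, while the hydrogencarbonate buffer protects C2 and the benzyl ethers from acid.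

Step 10
Reactants: 17 (2R,3R)-5,7-bis(benzyloxy)-2-[3,4-bis(benzyloxy)phenyl]chroman-3-yl 3-(benzyloxy)-4,5-dimethoxybenzoate
Product: 18 (2R,3R)-2-(3,4-dihydroxyphenyl)-5,7-dihydroxychroman-3-yl 3-hydroxy-4,5-dimethoxybenzoate
Conditions: H2 (1 atm), Pd(OH)2/C, THF/MeOH, rt
Reagents that add atoms: none
Why: Catalytic hydrogenolysis cleaves all five benzyl ethers, while the alkyl aroate, the cyclic C2–O1 bond and both stereocentres are expected to survive these neutral conditions, as is usual for benzylated flavan-3-yl gallates.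

**Compound list**

1 | 3-hydroxy-4,5-dimethoxybenzoic acid | COc1cc(C(=O)O)cc(O)c1OC | starting material
2 | benzyl 3-(benzyloxy)-4,5-dimethoxybenzoate | COc1cc(C(=O)OCc2ccccc2)cc(OCc2ccccc2)c1OC | intermediate
3 | 3-(benzyloxy)-4,5-dimethoxybenzoic acid | COc1cc(C(=O)O)cc(OCc2ccccc2)c1OC | intermediate
4 | [3-(benzyloxy)-4,5-dimethoxyphenyl](imidazol-1-yl)methanone (acyl imidazolide, not isolated) | COc1cc(C(=O)n2ccnc2)cc(OCc2ccccc2)c1OC | intermediate
5 | allyl 3-[3-(benzyloxy)-4,5-dimethoxyphenyl]-3-oxopropanoate | C=CCOC(=O)CC(=O)c1cc(OC)c(OC)c(OCc2ccccc2)c1 | intermediate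
6 | 3,5-bis(benzyloxy)phenol | Oc1cc(OCc2ccccc2)cc(OCc2ccccc2)c1 | starting material
7 | 3,5-bis(benzyloxy)-2-(hydroxymethyl)phenol (salicyl alcohol, magnesium salt in the flask, not isolated) | OCc1c(O)cc(OCc2ccccc2)cc1OCc1ccccc1 | intermediate
8 | 2,4-bis(benzyloxy)-6-hydroxybenzaldehyde | O=Cc1c(O)cc(OCc2ccccc2)cc1OCc1ccccc1 | intermediate
9 | 3,4-bis(benzyloxy)benzyl chloride | ClCc1ccc(OCc2ccccc2)c(OCc2ccccc2)c1 | starting material
10 | 2,4-bis(benzyloxy)-6-{[3,4-bis(benzyloxy)benzyl]oxy}benzaldehyde | O=Cc1c(OCc2ccc(OCc3ccccc3)c(OCc3ccccc3)c2)cc(OCc2ccccc2)cc1OCc1ccccc1 | intermediate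
11 | allyl 2-[3-(benzyloxy)-4,5-dimethoxybenzoyl]-3-(2,4-bis(benzyloxy)-6-{[3,4-bis(benzyloxy)benzyl]oxy}phenyl)prop-2-enoate (E/Z mixture) | C=CCOC(=O)C(=Cc1c(OCc2ccc(OCc3ccccc3)c(OCc3ccccc3)c2)cc(OCc2ccccc2)cc1OCc1ccccc1)C(=O)c1cc(OC)c(OC)c(OCc2ccccc2)c1 | intermediate
12 | zwitterion after the hydride shift: aryl oxocarbenium (ring A–O(+)=CH–ring B) tethered to the 1,3-dicarbonyl enolate, scandium-bound in the flask (not isolated) | C=CCOC(=O)C(Cc1c(OCc2ccccc2)cc(OCc2ccccc2)cc1[O+]=Cc1ccc(OCc2ccccc2)c(OCc2ccccc2)c1)=C([O-])c1cc(OC)c(OC)c(OCc2ccccc2)c1 | intermediate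
13 | allyl (2R)-5,7-bis(benzyloxy)-2-[3,4-bis(benzyloxy)phenyl]-3-[3-(benzyloxy)-4,5-dimethoxybenzoyl]chromane-3-carboxylate (C3 epimers) | C=CCOC(=O)C1(C(=O)c2cc(OC)c(OC)c(OCc3ccccc3)c2)Cc2c(OCc3ccccc3)cc(OCc3ccccc3)cc2O[C@@H]1c1ccc(OCc2ccccc2)c(OCc2ccccc2)c1 | intermediate
14 | (2R)-5,7-bis(benzyloxy)-2-[3,4-bis(benzyloxy)phenyl]-3-[3-(benzyloxy)-4,5-dimethoxybenzoyl]chromane-3-carboxylic acid (C3 epimers, not isolated) | OC(=O)C1(C(=O)c2cc(OC)c(OC)c(OCc3ccccc3)c2)Cc2c(OCc3ccccc3)cc(OCc3ccccc3)cc2O[C@@H]1c1ccc(OCc2ccccc2)c(OCc2ccccc2)c1 | intermediate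
15 | (2R)-5,7-bis(benzyloxy)-3-{[3-(benzyloxy)-4,5-dimethoxyphenyl](hydroxy)methylidene}-2-[3,4-bis(benzyloxy)phenyl]chromane (exocyclic enol, not isolated) | OC(c1cc(OC)c(OC)c(OCc2ccccc2)c1)=C1Cc2c(OCc3ccccc3)cc(OCc3ccccc3)cc2O[C@@H]1c1ccc(OCc2ccccc2)c(OCc2ccccc2)c1 | intermediate
16 | [(2S,3R)-5,7-bis(benzyloxy)-2-[3,4-bis(benzyloxy)phenyl]chroman-3-yl][3-(benzyloxy)-4,5-dimethoxyphenyl]methanone (2,3-cis) | O=C(c1cc(OC)c(OC)c(OCc2ccccc2)c1)[C@@H]1Cc2c(OCc3ccccc3)cc(OCc3ccccc3)cc2O[C@@H]1c1ccc(OCc2ccccc2)c(OCc2ccccc2)c1 | intermediate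
17 | (2R,3R)-5,7-bis(benzyloxy)-2-[3,4-bis(benzyloxy)phenyl]chroman-3-yl 3-(benzyloxy)-4,5-dimethoxybenzoate | COc1cc(C(=O)O[C@@H]2Cc3c(OCc4ccccc4)cc(OCc4ccccc4)cc3O[C@@H]2c2ccc(OCc3ccccc3)c(OCc3ccccc3)c2)cc(OCc2ccccc2)c1OC | intermediate
18 | (2R,3R)-2-(3,4-dihydroxyphenyl)-5,7-dihydroxychroman-3-yl 3-hydroxy-4,5-dimethoxybenzoate (CNP0331021.1) | COc1cc(C(=O)O[C@@H]2Cc3c(O)cc(O)cc3O[C@@H]2c2ccc(O)c(O)c2)cc(O)c1OC | target

**Step count and risks**

Total step count: 10. Longest linear sequence: 8 steps (steps 1, 2, 3, 6, 7, 8, 9, 10).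

Three steps most likely to fail:

Step 7. The hydride transfer may be too slow, because the electron-rich ring A lowers the electrophilicity of C4 and the ligand moderates the Lewis acid. The ligand may also give poor facial selectivity at C2, hydride donation from the ortho benzyl ether may compete, and the acid-labile electron-rich benzylic ether may be lost on prolonged heating. The fallback uses known chemistry and moves the enantiocontrol to a later, configurationally labile ketone. It sets out from 11. Achiral Sc(OTf)3 in ClCH2CH2Cl at 80 °C, the known racemic hydride-shift cyclisation of ortho-benzyloxy benzylidene 1,3-dicarbonyls, gives the racemic chromane F1. The conditions of step 8 turn this into the racemic cis ketone F2. LiN(i-Pr)2 with Me3SiCl (THF, −78 °C, in situ quench) gives the trimethylsilyl enol ether F3. One equivalent of O3 (CH2Cl2, −78 °C, then Me2S) cleaves the enol ether double bond to the racemic 2-arylchroman-3-one F4, whose C2 epimerises readily through the enol. Noyori asymmetric hydrogenation with dynamic kinetic resolution (RuCl2[(S)-xylbinap][(S)-daipen] or its mirror image, whichever delivers the 3R carbinol; t-BuOK, H2, i-PrOH) should give the (2R,3R)-cis alcohol F5. Steglich esterification of F5 with acid 3 (DCC, DMAP, CH2Cl2) comes back to the route at 17.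

Step 9. The aryl group may migrate in place of C3, the hindered axial ketone may react slowly, or the peracid may attack the electron-rich rings. The fallback replaces oxygen insertion by cleavage and re-acylation. It sets out from 16. LiN(i-Pr)2 with Me3SiCl (THF, −78 °C, in situ quench to suppress ring opening of the enolate) gives the silyl enol ether F6. O3 (one equivalent, CH2Cl2, −78 °C, then Me2S) gives the (2R)-chroman-3-one F7. LiBH(s-Bu)3 (THF, −78 °C) should deliver hydride anti to ring B and give the cis alcohol F5, the known outcome for benzylated flavan-3-ones. Esterification with acid 3 (DCC, DMAP, CH2Cl2) comes back at 17.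

Step 8. The kinetic cis configuration may be lost, either by poor facial selectivity in the ketonisation or by amine-mediated epimerisation to the trans ketone after it, and C-allylation of the palladium enolate may compete. The fallback sets C3 in a separate stoichiometric operation. It sets out from 13. Deallylation and decarboxylation are run as before without regard to the C3 outcome, giving 16 mixed with its C3 epimer, the 2,3-trans ketone [(2S,3S)-5,7-bis(benzyloxy)-2-[3,4-bis(benzyloxy)phenyl]chroman-3-yl][3-(benzyloxy)-4,5-dimethoxyphenyl]methanone F8. The mixture is converted into its lithium enolate (LiN(i-Pr)2, THF, −78 °C) and added to a cold THF solution of 2,6-di-tert-butylphenol. This bulky proton donor should protonate C3 anti to ring B, and a neutral cold work-up should preserve the result. The fallback comes back at 16.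

Further compounds
F1 | step 7 | racemic allyl 5,7-bis(benzyloxy)-2-[3,4-bis(benzyloxy)phenyl]-3-[3-(benzyloxy)-4,5-dimethoxybenzoyl]chromane-3-carboxylate | C=CCOC(=O)C1(C(=O)c2cc(OC)c(OC)c(OCc3ccccc3)c2)Cc2c(OCc3ccccc3)cc(OCc3ccccc3)cc2OC1c1ccc(OCc2ccccc2)c(OCc2ccccc2)c1
F2 | step 7 | racemic 2,3-cis [5,7-bis(benzyloxy)-2-[3,4-bis(benzyloxy)phenyl]chroman-3-yl][3-(benzyloxy)-4,5-dimethoxyphenyl]methanone | O=C(c1cc(OC)c(OC)c(OCc2ccccc2)c1)C1Cc2c(OCc3ccccc3)cc(OCc3ccccc3)cc2OC1c1ccc(OCc2ccccc2)c(OCc2ccccc2)c1
F3 | step 7 | racemic 5,7-bis(benzyloxy)-3-{[3-(benzyloxy)-4,5-dimethoxyphenyl](trimethylsilyloxy)methylidene}-2-[3,4-bis(benzyloxy)phenyl]chromane | C[Si](C)(C)OC(c1cc(OC)c(OC)c(OCc2ccccc2)c1)=C1Cc2c(OCc3ccccc3)cc(OCc3ccccc3)cc2OC1c1ccc(OCc2ccccc2)c(OCc2ccccc2)c1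
F4 | step 7 | racemic 5,7-bis(benzyloxy)-2-[3,4-bis(benzyloxy)phenyl]chroman-3-one | O=C1Cc2c(OCc3ccccc3)cc(OCc3ccccc3)cc2OC1c1ccc(OCc2ccccc2)c(OCc2ccccc2)c1
F5 | step 7 | (2R,3R)-5,7-bis(benzyloxy)-2-[3,4-bis(benzyloxy)phenyl]chroman-3-ol | O[C@@H]1Cc2c(OCc3ccccc3)cc(OCc3ccccc3)cc2O[C@@H]1c1ccc(OCc2ccccc2)c(OCc2ccccc2)c1
F6 | step 9 | (2R)-5,7-bis(benzyloxy)-3-{[3-(benzyloxy)-4,5-dimethoxyphenyl](trimethylsilyloxy)methylidene}-2-[3,4-bis(benzyloxy)phenyl]chromane | C[Si](C)(C)OC(c1cc(OC)c(OC)c(OCc2ccccc2)c1)=C1Cc2c(OCc3ccccc3)cc(OCc3ccccc3)cc2O[C@@H]1c1ccc(OCc2ccccc2)c(OCc2ccccc2)c1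
F7 | step 9 | (2R)-5,7-bis(benzyloxy)-2-[3,4-bis(benzyloxy)phenyl]chroman-3-one | O=C1Cc2c(OCc3ccccc3)cc(OCc3ccccc3)cc2O[C@@H]1c1ccc(OCc2ccccc2)c(OCc2ccccc2)c1
F8 | step 8 | [(2S,3S)-5,7-bis(benzyloxy)-2-[3,4-bis(benzyloxy)phenyl]chroman-3-yl][3-(benzyloxy)-4,5-dimethoxyphenyl]methanone (2,3-trans) | O=C(c1cc(OC)c(OC)c(OCc2ccccc2)c1)[C@H]1Cc2c(OCc3ccccc3)cc(OCc3ccccc3)cc2O[C@@H]1c1ccc(OCc2ccccc2)c(OCc2ccccc2)c1
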